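**The trap.** Saturday's right-handed product reads 0% at 50.0 min, which looks like no reaction, but the scatter is 1 percentage point, so right-handed substrate may be turning over beneath it.

| setting | Saturday's | Monday's | flask |
|---|---|---|---|
| left-handed substrate | 0.30 M | 0.15 M | 0.30 M |
| right-handed substrate | 0.30 M | 0.15 M | 0.30 M |
| gas | 59 mM (held) | 59 mM (held) | 59 mM (held) |
| precatalyst | 0.81 mM | 0.81 mM | 0.81 mM |
| remark | the very flask that is asked about, followed so far | run made earlier |  |
| time |  |  | 6.0 h |

Saturday's run (percent of the left-handed substrate and right-handed substrate together charged)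

| time / min | left-handed product / % | right-handed product / % | left-handed substrate / % |
|---|---|---|---|
| 15.0 | 8.7 | 0 | 40.7 |
| 30.0 | 24.7 | 0 | 26.7 |
| 50.0 | 38.2 | 0 | 9.2 |
| 60.0 | 44.6 | 1.0 | 8.0 |
| 80.0 | 46.8 | 1.6 | 2.4 |
| 90.0 | 47.1 | 0.5 | 2.0 |
| 120 | 49.6 | 1.8 | 0 |

Monday's run (percent of the left-handed substrate and right-handed substrate together charged)

| time / h | left-handed product / % | right-handed product / % | left-handed substrate / % |
|---|---|---|---|
| 0.133 | 3.8 | 0.3 | 45.5 |
| 0.333 | 18.3 | 0 | 30.4 |
| 0.667 | 38.7 | 0.3 | 10.7 |
| 1.00 | 46.0 | 2.1 | 2.7 |
| 1.33 | 48.5 | 2.3 | 0 |
| 2.00 | 50.9 | 3.7 | 1.3 |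
| 2.50 | 49.2 | 2.7 | 0 |

(readings scatter by 1 percentage point)

- catalyst is single-handed; left-handed substrate and right-handed substrate are mirror images of each other, charged as a racemate, each of them at the stated concentration
- at the start none of the gas is in solution
- an excess is the difference of the two amounts in percent of their sum
- an excess is below zero if the other one leads

* excess of left-handed product over right-handed product in the product at 40 min
* excess of left-handed product over right-handed product in the product at 6.0 h
* part of the left-handed substrate and right-handed substrate charged together that has reacted at 6.0 h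

**Fast end.** Saturday's [left-handed substrate] falls from 26.7% to 9.2% between 30.0 min and 50.0 min, a first-order constant of 0.0533 min⁻¹. Monday's run, at half the charge, gives about the same, 0.0521 min⁻¹, so I carry each as a working slope of its own stretch, not as a constant of the whole decay. Running Saturday's line back to the full charge gives an induction of 18.2 min.

**Slow end.** Saturday's left-handed substrate reads 0% at 120 min, so I hold left-handed product at half of the charge from then on. Saturday's last right-handed reading, 1.8%, gives 0.0212 h⁻¹. Joined to the fast end, that makes the excess at 6.0 h 79.6%.

**Weak link.** That reading carries a scatter of 1 point. The two runs do not keep the same time: Saturday's left-handed substrate reads 8.0% at 60.0 min, Monday's 2.7% at 1.00 h, and Monday's line runs back to a shorter induction, 10.4 min. So I assume one slow constant for both runs and pool 1.8%, 3.7% and 2.7%, each counted from its own run's induction. This gives the slow constant, the fraction of right-handed substrate converted per hour after the induction: 0.0280 h⁻¹. Right-handed product reaches 7.38% at 6.0 h, so I commit to an excess of 74.3% there and 57.4% reacted. At 40 min my excess is 97.1%.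

**The forecast.** It gives 97%, 75% and 57%, from a selectivity of about 120, “assuming the catalyst survives”. Its late excess stands 0.70 points above mine.

**The result.** Saturday's flask gives 97.8% at 40 min, and 72.7% with 57.9% reacted at 6.0 h, so the forecast stands within its margin.

    2 catalyst ⇌ resting dimer, settled at all times (K = 970 M⁻¹)
    gas ⇌ partner, rate k2*(csat - [partner]) (kL = 0.180 min⁻¹)
    partner + precatalyst → catalyst + spent reagent (k = 2.70 M⁻¹ min⁻¹)
    partner + catalyst + left-handed substrate → catalyst + left-handed product (k = 3000 M⁻² min⁻¹)
    partner + catalyst + right-handed substrate → catalyst + right-handed product (k = 21.0 M⁻² min⁻¹)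

At 6.0 h Saturday's flask keeps less of its left-handed substrate than of its right-handed substrate, 0% against 84%, and holds 7.89% right-handed product. That puts its slow constant at 0.0302 h⁻¹. The constant moves in the neighbour charged with 0.0014 M of precatalyst, 1.73 times Saturday's charge: counted from the same induction, its 10.9% right-handed product gives 0.0432 h⁻¹, and its excess at 6.0 h, against the forecast's 75%, is 64.2%.

The data are simulated from invented constants, noise included.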